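# Synthesis plan for the daucane veratrate 21 by catalytic conjugate vinylation–aldol on a cycloheptadienone

## The problem

Compound 21 is the 3,4-dimethoxybenzoate of a daucane diol: a cyclopentane (ring A) and a cycloheptene (ring B) share the C1–C5 bond and are trans-fused. Daucane numbering is used throughout: C1 is the quaternary carbon with methyl C15, C2 and C3 are the ring A methylenes, C4 is the tertiary carbinol carbon with the isopropyl group, C5 the ring-fusion methine, C6 the ester-bearing carbon, and C7, C8 (methyl C14), C9 and C10 complete ring B with the C8=C9 alkene. The four stereocentres, (1R,4R,5S,6S), are contiguous around C5. C1 is an all-carbon quaternary centre with no neighbouring group through which it could be corrected, so it must be set first and in the absolute sense. It can then control C5, and C5 with its two oxygenated neighbours can control C6 (hydride delivery steered by the C4 oxygen) and C4 (carbonyl addition through a chelate to the C6 oxygen). Rough treatment is excluded by three features: the C8=C9 alkene lies β,γ to C6 and slips into conjugation under acid or base whenever C6 is a carbonyl group; the 1,3-dioxygenation at C4/C6 makes every ketone intermediate a candidate for retro-aldol cleavage or β-elimination; and the aryl ester must survive. The feature that opens the molecule is the sequence C1–C5–C6(O): with C6 as a ketone, C1 is the β- and C5 the α-carbon, the two arms of ring A (C2 on C1, C4 on C5) stand trans, and C4 bears oxygen. This is the imprint of a conjugate addition at C1 followed by an aldol reaction at C5 on a cycloheptenone that already carries both methyl groups and C8=C9. What remains is the closure of ring A at C3–C4 with the correct carbinol configuration and the exchange of oxidation levels between C4 and C6.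

## Retrosynthesis

**21 to 20 (cut C3–C4).** Ring A is opened at C3–C4, read as the addition of a C3 organometallic to a C4 ketone. The neighbouring cuts are less attractive: C1–C2 and C4–C5 are reserved for the three-component step, and C2–C3 (metathesis) would need an extra vinyl group and a later hydrogenation. The precursor, iodo ketone 20, is monocyclic and has lost the C4 stereocentre. The forward reaction must close a trans-fused five-membered ring and place the new hydroxyl cis to C6; a samarium Barbier reaction with chelation to the C6 ester oxygen is asked to do both. The veratrate is already in place, so the ring closure ends the synthesis.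

**20 to 16 (functional-group changes at C3 and C4).** The iodide of 20 comes from primary alcohol 18 through iodide 19 (ketone by oxidation of the C4 carbinol), and 18 comes from the vinyl group of 16. No carbon–carbon bond is cut. The forward steps must hydroborate the vinyl group beside the trisubstituted C8=C9 alkene, iodinate the primary hydroxyl beside a hindered secondary one, and oxidise C4 without eliminating the β-acyloxy group.

**16 to 14 to 12 (ester C–O bond, then C6–H).** Removing the veratroyl group (from acid chloride 15) gives diol 14, and 14 is the reduction product of β-hydroxy ketone 12. This pair of steps exchanges the oxidation levels of C4 and C6 without protecting groups. The C4 hydroxyl of 12 steers the hydride to set C6, and the steric difference between the two hydroxyls of 14 lets the ester go to O6 alone. The alternative, oxidising C4 first, would give a β-diketone in which C5 is lost by enolisation and the C6 carbonyl competes in the ring closure.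

**12 to 6 + 9 + 10 (cut C1–C2 and C4–C5).** This is the central cut. Both bonds to the stereogenic pair C1/C5 are broken, giving the achiral dienone 6, vinylalane 9 and isobutyraldehyde 10. All fifteen skeletal carbons, both oxygens and the C8=C9 alkene are present after one operation. The forward reaction must add vinyl to one enantioface at C1, keep the enolate regiodefined at C5, and capture the aldehyde trans to the vinyl group.

**6 to 4 to 3 to 2 to 1 (one-carbon ring expansion).** C5 of 6 is taken out as the inserted carbon, which leads back to siloxycyclopropane 4 and the six-membered silyl dienol ether 3. Ether 3 is the Birch product of aryl silyl ether 2, made from 2,5-dimethylphenol 1. This route fixes the enone regiochemistry and delivers C8=C9 in its skipped position from the aromatic ring. Direct enolisation of a cyclohexenone would give the wrong regioisomer, which is why the enol ether is taken from the arene.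

**9 to 7 + 8.** The alane is cut at the Al–vinyl bond to vinylmagnesium bromide 7 and diisobutylaluminium chloride 8, both commercial.

## Roads not taken

**Alternative 1:** Ring B would be cut at C1–C10 and C5–C6, leaving ring A as the enantiopure sulfinyl enone A2 and the 4-methyl-3-oxidopyrylium ylide released from acetoxypyranone A3 with Et3N. The forward [5+2] cycloaddition across C5=C1 of A2 would give the oxa-bridged adduct A1.

- Merits: ring B and both fusion bonds form in one step, and the quaternary C1 and the C6 oxygen (as the ether bridge) are set together relative to each other. The sulfinyl group activates the tetrasubstituted alkene and supplies absolute control.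
- Weak points: the dipolarophile is tetrasubstituted and the step must create two adjacent fully substituted carbons. The adduct is necessarily cis at C1/C5, so the trans fusion depends on how C5 is protonated after the sulfur is removed. A1 also carries surplus functionality: the C9 carbonyl must be removed with migration of C7=C8 to C8=C9, the C10–O bond must be cleaved, and isopropyl must be added to the C4 ketone. The chirality source is stoichiometric.
- Comparison: this road is better in that ring B and the C6 configuration come from a single step, whereas the chosen plan needs a separate reduction (step 7) and a late ring closure (step 12). Against this the chosen plan sets C1 with a catalyst, obtains the C1/C5 trans relationship directly, and carries no atom that must later be removed.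

**Alternative 2:** Ring B would be cut at C7–C8 and C1–C10, leading to diazo ester A5 and ketal diene A6. With Rh2(S-DOSP)4 (or its antipode) the vinylcarbenoid from A5 would cyclopropanate the vinyl group of A6, and the cis-divinylcyclopropane would rearrange to the bicyclic diene ester A4.

- Merits: the step is catalytic and asymmetric, and it makes the seven-membered ring, the quaternary C1 and the C8=C9 alkene in its final place in one step. In A4 the C5=C6 alkene is electron-rich while C8=C9 is an enoate, so a hydroboration anti to the angular methyl could set C5–H and C6–OH together.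
- Weak points: the Cope step must form the quaternary centre at the tetrasubstituted terminus of A6, and the enantioselectivity of this annulation varies with diene substitution. The ester at C8 has to be reduced to the C14 methyl through an allylic intermediate without transposition. The isopropyl group has to be added intermolecularly to an enolisable, hindered cyclopentanone.
- Comparison: this is the closest competitor and is about as short. It is better in building ring B rather than obtaining it by ring expansion, and in setting C5 and C6 in one step. The chosen plan sets against it that every carbon arrives at its final oxidation level, that the quaternary centre is made by a reaction class with direct precedent on β-methyl cycloheptenones, and that the isopropyl carbinol forms intramolecularly under chelation.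

Key step: step 6

Remark on the chemistry: the enantiomer of the carbene ligand is taken to be the one that gives (S)-configured C1 in 11 and 12, its sense of induction being assumed to parallel that on simple β-methyl cycloalkenones.

Remark on the chemistry: the C4 carbinol of 12 is drawn anti to C1 (1'R), as a closed transition state of a ring enolate predicts; it is used once, in step 7, and is destroyed in step 11.

## Route

Step 1
Reactants: 1 2,5-dimethylphenol
Product: 2 tert-butyl(2,5-dimethylphenoxy)dimethylsilane
Conditions: TBSCl, imidazole, DMF, 23 °C
Reagents that add atoms: tert-butyldimethylsilyl chloride, CC(C)(C)[Si](C)(C)Cl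
Why: Standard silylation of a phenol; the bulky silyl group is chosen because aryl silyl ethers of this size withstand dissolving-metal reduction and the O–Si bond is later the trigger for ring expansion.

Step 2
Reactants: 2 tert-butyl(2,5-dimethylphenoxy)dimethylsilane
Product: 3 tert-butyl[(2,5-dimethylcyclohexa-1,4-dien-1-yl)oxy]dimethylsilane
Conditions: Li, NH3 (l), THF, t-BuOH, −78 → −33 °C; MeOH quench
Reagents that add atoms: none
Why: Birch reduction; the oxygen and both methyl groups end on the two remaining alkenes, which gives the tetrasubstituted silyl enol ether regiospecifically and the future C8=C9 alkene in its skipped position.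

Step 3
Reactants: 3 tert-butyl[(2,5-dimethylcyclohexa-1,4-dien-1-yl)oxy]dimethylsilane
Product: 4 tert-butyl[(3,6-dimethylbicyclo[4.1.0]hept-3-en-1-yl)oxy]dimethylsilane (racemic)
Conditions: CH2I2, Zn–Cu couple, Et2O, reflux; pyridine work-up
Reagents that add atoms: diiodomethane, ICI
Why: Simmons–Smith cyclopropanation; the electrophilic zinc carbenoid selects the electron-rich enol ether alkene over the trialkyl alkene, and the pyridine work-up removes ZnI2 so that the acid-labile siloxycyclopropane survives.

Step 4
Reactants: 4 tert-butyl[(3,6-dimethylbicyclo[4.1.0]hept-3-en-1-yl)oxy]dimethylsilane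
Product: 6 3,6-dimethylcyclohepta-2,5-dien-1-one, via 3-chloro-3,6-dimethylcyclohept-5-en-1-one 5 (not isolated)
Conditions: FeCl3, DMF, 0 °C; then NaOAc, MeOH, 0 → 23 °C
Reagents that add atoms: none
Why: FeCl3-mediated one-carbon ring expansion of a siloxycyclopropane: trivalent iron cleaves the O–Si bond, the iron alkoxide fragments at the internal cyclopropane bond to the tertiary β-keto radical, and chlorine transfer gives 5. Acetate then removes HCl through the enolate on the inserted carbon (E1cB), which places the new alkene in conjugation and leaves the other one skipped.

Step 5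
Reactants: 7 vinylmagnesium bromide; 8 diisobutylaluminium chloride
Product: 9 diisobutyl(vinyl)aluminium
Conditions: THF/hexane, 0 → 23 °C; solution decanted from the magnesium salts and used at once
Reagents that add atoms: none
Why: Salt metathesis (transmetalation from magnesium to aluminium), the usual entry to mixed alkenyl(dialkyl)alanes; the reagent is not purified.

Step 6
Reactants: 6 3,6-dimethylcyclohepta-2,5-dien-1-one; 9 diisobutyl(vinyl)aluminium; 10 isobutyraldehyde
Product: 12 (6S,7R)-6-ethenyl-7-[(1R)-1-hydroxy-2-methylpropyl]-3,6-dimethylcyclohept-3-en-1-one, via diisobutylaluminium enolate 11 (not isolated)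
Conditions: Cu(OTf)2 (5 mol %), chiral sulfonate-bearing NHC ligand (imidazolinium sulfonate premetalated with Ag2O, 5 mol %), THF, −78 → −50 °C; then 10, −78 °C; aq. potassium sodium tartrate
Reagents that add atoms: none
Why: The carbene-bound copper centre takes the vinyl group from 9, adds it to the β-carbon C1 of the enone part of 6 through a copper–alkene complex and reductive elimination, and leaves the regiodefined aluminium enolate 11 (C5=C6–O–Al). The closest known reaction type is the copper-catalysed enantioselective conjugate addition of alkenylaluminium reagents to β-methyl cycloalkenones with aldehyde capture of the aluminium enolate; 6 differs only by its remote skipped alkene. No ring is closed; the step forms C1–C2 and C4–C5 and brings all fifteen skeletal carbons together. C1 is set by the chiral ligand, which selects one enantioface of the enone. C5 is set by the substrate: the aldehyde should approach the enolate anti to the vinyl group, the C1 substituent with the smaller conformational demand and therefore the one placed pseudoaxial, which gives the trans arrangement of C2 and C4. C4 follows from a closed six-membered transition state of the ring (E)-enolate (anti aldol) and is needed only to steer step 7. The step needs 1,4- over 1,2-addition and transfer of vinyl in preference to isobutyl, which the copper catalyst and the sp2 ligand on aluminium secure. It also needs the C8=C9 alkene and the C7 methylene to stay untouched, which the non-basic, Lewis-acidic medium and the low temperature secure, since only C1=C5 is conjugated to the carbonyl group.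

Step 7
Reactants: 12 (6S,7R)-6-ethenyl-7-[(1R)-1-hydroxy-2-methylpropyl]-3,6-dimethylcyclohept-3-en-1-one
Product: 14 (1S,6S,7S)-6-ethenyl-7-[(1R)-1-hydroxy-2-methylpropyl]-3,6-dimethylcyclohept-3-en-1-ol, via diethylboron chelate 13 (not isolated)
Conditions: Et2BOMe, THF/MeOH (4:1), −78 °C; NaBH4; AcOH quench, MeOH co-evaporation
Reagents that add atoms: none
Why: Narasaka–Prasad reduction: Et2BOMe locks the β-hydroxy ketone as the six-membered boron chelate 13 and external hydride adds axially, giving the 1,3-syn diol. With the anti aldol this places the C6 hydroxyl trans to the C5 side chain (H5 and H6 anti), the configuration of 21; at −78 °C the β,γ-alkene should not migrate.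

Step 8
Reactants: 14 (1S,6S,7S)-6-ethenyl-7-[(1R)-1-hydroxy-2-methylpropyl]-3,6-dimethylcyclohept-3-en-1-ol; 15 3,4-dimethoxybenzoyl chloride
Product: 16 (1S,6S,7R)-6-ethenyl-7-[(1R)-1-hydroxy-2-methylpropyl]-3,6-dimethylcyclohept-3-en-1-yl 3,4-dimethoxybenzoate
Conditions: 15 (1.1 equiv), pyridine, DMAP (cat.), CH2Cl2, −20 → 0 °C
Reagents that add atoms: none
Why: Site-selective acylation with nucleophilic catalysis: the ring hydroxyl at C6 is far more accessible than the C4 hydroxyl, which is flanked by the isopropyl group and by C5 next to the quaternary C1. The ester is the one required in 21 and meanwhile protects O6.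

Step 9
Reactants: 16 (1S,6S,7R)-6-ethenyl-7-[(1R)-1-hydroxy-2-methylpropyl]-3,6-dimethylcyclohept-3-en-1-yl 3,4-dimethoxybenzoate
Product: 18 (1S,6S,7R)-6-(2-hydroxyethyl)-7-[(1R)-1-hydroxy-2-methylpropyl]-3,6-dimethylcyclohept-3-en-1-yl 3,4-dimethoxybenzoate, via B-alkyl-9-BBN adduct 17 (not isolated)
Conditions: 9-BBN (2.5 equiv), THF, 0 → 23 °C; then NaBO3·4H2O, H2O, 23 °C
Reagents that add atoms: sodium perborate (used as the tetrahydrate), [Na+].[Na+].O[B-]1(O)OO[B-](O)(O)OO1
Why: Anti-Markovnikov hydroboration with a bulky dialkylborane, which adds to the monosubstituted alkene far faster than to the trisubstituted C8=C9 and leaves the ester alone; perborate oxidises the C–B bond under conditions mild enough for the aryl ester. The excess reagent allows for any O–B bond formed at the C4 hydroxyl, which is released again on work-up.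

Step 10
Reactants: 18 (1S,6S,7R)-6-(2-hydroxyethyl)-7-[(1R)-1-hydroxy-2-methylpropyl]-3,6-dimethylcyclohept-3-en-1-yl 3,4-dimethoxybenzoate
Product: 19 (1S,6S,7R)-7-[(1R)-1-hydroxy-2-methylpropyl]-6-(2-iodoethyl)-3,6-dimethylcyclohept-3-en-1-yl 3,4-dimethoxybenzoate
Conditions: PPh3, I2, imidazole, CH2Cl2, 0 °C
Reagents that add atoms: iodine, II
Why: Appel-type iodination: the primary alkoxyphosphonium ion is displaced by iodide in an SN2 step, whereas the hindered secondary C4 hydroxyl should not be activated at 0 °C.

Step 11
Reactants: 19 (1S,6S,7R)-7-[(1R)-1-hydroxy-2-methylpropyl]-6-(2-iodoethyl)-3,6-dimethylcyclohept-3-en-1-yl 3,4-dimethoxybenzoate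
Product: 20 (1S,6S,7S)-6-(2-iodoethyl)-3,6-dimethyl-7-(2-methylpropanoyl)cyclohept-3-en-1-yl 3,4-dimethoxybenzoate
Conditions: Dess–Martin periodinane, NaHCO3, CH2Cl2, 0 → 23 °C
Reagents that add atoms: none
Why: Dess–Martin oxidation of a hindered secondary alcohol under buffered, near-neutral conditions, which tolerate the primary iodide and avoid β-elimination of the veratrate from the new β-acyloxy ketone; the C4 stereocentre is removed here on purpose.

Step 12
Reactants: 20 (1S,6S,7S)-6-(2-iodoethyl)-3,6-dimethyl-7-(2-methylpropanoyl)cyclohept-3-en-1-yl 3,4-dimethoxybenzoate
Product: 21 (3R,3aS,4S,8aR)-3-hydroxy-6,8a-dimethyl-3-(propan-2-yl)-1,2,3,3a,4,5,8,8a-octahydroazulen-4-yl 3,4-dimethoxybenzoate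
Conditions: SmI2 (2.5 equiv), NiI2 (cat.), THF, 0 °C, slow addition of 20; aq. NH4Cl
Reagents that add atoms: none
Why: Intramolecular samarium Barbier reaction, a five-membered ring closure in which the C3 organosamarium formed by two-electron reduction of the iodide adds to the C4 carbonyl group; the trans arrangement of the two arms at C1 and C5 makes the new ring trans-fused. The new C4 centre is controlled by trivalent samarium bridging the ketone oxygen and the C6 ester oxygen, which turns the carbonyl oxygen towards C6 and the isopropyl group towards H5, so the hydroxyl should end cis to C6 as in 21. Without a strongly donating cosolvent SmI2 should not reduce the electron-rich aryl ester, and NiI2 speeds the reduction of the iodide.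

## Compound list

1 | 2,5-dimethylphenol | Cc1ccc(C)c(O)c1 | starting material
2 | tert-butyl(2,5-dimethylphenoxy)dimethylsilane | Cc1ccc(C)c(O[Si](C)(C)C(C)(C)C)c1 | intermediate
3 | tert-butyl[(2,5-dimethylcyclohexa-1,4-dien-1-yl)oxy]dimethylsilane | CC1=C(O[Si](C)(C)C(C)(C)C)CC(C)=CC1 | intermediate
4 | tert-butyl[(3,6-dimethylbicyclo[4.1.0]hept-3-en-1-yl)oxy]dimethylsilane (racemic, cis-fused cyclopropane) | CC1=CCC2(C)CC2(O[Si](C)(C)C(C)(C)C)C1 | intermediate
5 | 3-chloro-3,6-dimethylcyclohept-5-en-1-one (racemic, not isolated) | CC1=CCC(C)(Cl)CC(=O)C1 | intermediate
6 | 3,6-dimethylcyclohepta-2,5-dien-1-one | CC1=CC(=O)CC(C)=CC1 | intermediate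
7 | vinylmagnesium bromide | C=C[Mg]Br | starting material
8 | diisobutylaluminium chloride | CC(C)C[Al](Cl)CC(C)C | starting material
9 | diisobutyl(vinyl)aluminium | C=C[Al](CC(C)C)CC(C)C | intermediate
10 | isobutyraldehyde (2-methylpropanal) | CC(C)C=O | starting material
11 | diisobutylaluminium (3S)-3-ethenyl-3,6-dimethylcyclohepta-1,5-dien-1-olate (not isolated) | C=C[C@]1(C)CC=C(C)CC(O[Al](CC(C)C)CC(C)C)=C1 | intermediate
12 | (6S,7R)-6-ethenyl-7-[(1R)-1-hydroxy-2-methylpropyl]-3,6-dimethylcyclohept-3-en-1-one | C=C[C@]1(C)CC=C(C)CC(=O)[C@H]1[C@H](O)C(C)C | intermediate
13 | diethylboron chelate of 12, (6S,7R)-7-[(1R)-1-(diethylboranyloxy)-2-methylpropyl]-6-ethenyl-3,6-dimethylcyclohept-3-en-1-one (not isolated) | C=C[C@]1(C)CC=C(C)CC(=O)[C@H]1[C@H](OB(CC)CC)C(C)C | intermediate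
14 | (1S,6S,7S)-6-ethenyl-7-[(1R)-1-hydroxy-2-methylpropyl]-3,6-dimethylcyclohept-3-en-1-ol | C=C[C@]1(C)CC=C(C)C[C@H](O)[C@H]1[C@H](O)C(C)C | intermediate
15 | 3,4-dimethoxybenzoyl chloride (veratroyl chloride) | COc1ccc(C(Cl)=O)cc1OC | starting material
16 | (1S,6S,7R)-6-ethenyl-7-[(1R)-1-hydroxy-2-methylpropyl]-3,6-dimethylcyclohept-3-en-1-yl 3,4-dimethoxybenzoate | C=C[C@]1(C)CC=C(C)C[C@H](OC(=O)c2ccc(OC)c(OC)c2)[C@H]1[C@H](O)C(C)C | intermediate
17 | B-alkyl-9-BBN adduct of 16: the 2-(9-borabicyclo[3.3.1]nonan-9-yl)ethyl analogue of 18, all stereocentres as in 16 (not isolated) | C1CCC2CCCC1B2CC[C@]3(C)CC=C(C)C[C@H](OC(=O)c4ccc(OC)c(OC)c4)[C@H]3[C@H](O)C(C)C | intermediate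
18 | (1S,6S,7R)-6-(2-hydroxyethyl)-7-[(1R)-1-hydroxy-2-methylpropyl]-3,6-dimethylcyclohept-3-en-1-yl 3,4-dimethoxybenzoate | OCC[C@]1(C)CC=C(C)C[C@H](OC(=O)c2ccc(OC)c(OC)c2)[C@H]1[C@H](O)C(C)C | intermediate
19 | (1S,6S,7R)-7-[(1R)-1-hydroxy-2-methylpropyl]-6-(2-iodoethyl)-3,6-dimethylcyclohept-3-en-1-yl 3,4-dimethoxybenzoate | ICC[C@]1(C)CC=C(C)C[C@H](OC(=O)c2ccc(OC)c(OC)c2)[C@H]1[C@H](O)C(C)C | intermediate
20 | (1S,6S,7S)-6-(2-iodoethyl)-3,6-dimethyl-7-(2-methylpropanoyl)cyclohept-3-en-1-yl 3,4-dimethoxybenzoate | ICC[C@]1(C)CC=C(C)C[C@H](OC(=O)c2ccc(OC)c(OC)c2)[C@H]1C(=O)C(C)C | intermediate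
21 | (3R,3aS,4S,8aR)-3-hydroxy-6,8a-dimethyl-3-(propan-2-yl)-1,2,3,3a,4,5,8,8a-octahydroazulen-4-yl 3,4-dimethoxybenzoate (daucane numbering 1R,4R,5S,6S) | COc1ccc(C(=O)O[C@H]2CC(C)=CC[C@@]3(C)CC[C@@](O)(C(C)C)[C@H]23)cc1OC | target

## Step count and least certain steps

Total step count: 12. Longest linear sequence: 11 steps (steps 1–4 and 6–12, from 1); step 5 is a one-step side branch that prepares the alane.

**Step 6 (key step).** The most likely failure is poor facial discrimination in the aldol capture, because the two C1 substituents (methyl and vinyl) differ little in size. Competing transfer of isobutyl, reduction of 10 by β-hydride transfer from the alane, and a lower enantiomeric ratio than on simple β-methyl cycloheptenones (the second alkene flattens the ring) are also possible. Fallback, from 6 and 9 back to 12: the two bond formations are separated. The conjugate addition is run alone and enolate 11 is silylated (Me3SiOTf, Et3N) to the trimethylsilyl enol ether F1, which can be purified. A Mukaiyama aldol reaction of F1 with 10 (TiCl4, CH2Cl2, −78 °C) then goes through an open transition state, in which the Lewis-acid-bound aldehyde should respond more strongly to the difference between the two enolate faces, and gives 12.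

**Step 12.** Three things may go wrong. The transient C3 radical can attack the C8=C9 alkene (a 5-hexenyl-type cyclisation) before it is reduced to the organosamarium. Electron transfer to the aryl ester can compete. Loss of the samarium chelate would erode the selectivity at C4.

**Step 4.** Cleavage of the bulky silyl ether by FeCl3 may be slow. More seriously, the alkenes of 6 may migrate into conjugation during the base-promoted loss of HCl, since both the C7 and the C10 methylene of 6 are activated. Fallback, from 3 back to 6: dibromocarbene (CHBr3, KOt-Bu, pentane, −20 °C) is added to the enol ether alkene of 3 to give the dibromocyclopropane F2. This opens on gentle warming, with loss of the silyl bromide, to the 2-bromodienone F3. Hydrodebromination under neutral conditions (Pd(PPh3)4 cat., Bu3SnH, THF, 23 °C) then gives 6 without any base.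

**Step 7.** Hydride delivery under chelate control may be overridden by the ring, since attack anti to the C5 side chain leads to the 6-epimer. The outcome also depends on the C4 configuration supplied by step 6, and the site selectivity of step 8 rests on this diol. Fallback, from 12 back to 16: silylation of 12 (Et3SiOTf, 2,6-lutidine) gives the triethylsilyl ether F4. Reduction with LiBH(s-Bu)3 from the face opposite the C5 side chain gives the 6-epi alcohol F5. Mitsunobu esterification with veratric acid (PPh3, DIAD) inverts C6 and gives the silyl-protected ester F6. HF·pyridine then removes the silyl group and gives 16, so that neither the directed reduction nor the selective acylation is needed.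

## Further compounds

F1 | step 6 | {[(3S)-3-ethenyl-3,6-dimethylcyclohepta-1,5-dien-1-yl]oxy}trimethylsilane | C=C[C@]1(C)CC=C(C)CC(O[Si](C)(C)C)=C1
F2 | step 4 | tert-butyl[(7,7-dibromo-3,6-dimethylbicyclo[4.1.0]hept-3-en-1-yl)oxy]dimethylsilane (racemic) | CC1=CCC2(C)C(Br)(Br)C2(O[Si](C)(C)C(C)(C)C)C1
F3 | step 4 | 2-bromo-3,6-dimethylcyclohepta-2,5-dien-1-one | CC1=C(Br)C(=O)CC(C)=CC1
F4 | step 7 | triethylsilyl ether of 12 at the C4 oxygen | C=C[C@]1(C)CC=C(C)CC(=O)[C@H]1[C@H](O[Si](CC)(CC)CC)C(C)C
F5 | step 7 | 6-epi alcohol: C6 epimer of diol 14 with the C4 oxygen as triethylsilyl ether | C=C[C@]1(C)CC=C(C)C[C@@H](O)[C@H]1[C@H](O[Si](CC)(CC)CC)C(C)C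
F6 | step 7 | triethylsilyl ether of 16 at the C4 oxygen | C=C[C@]1(C)CC=C(C)C[C@H](OC(=O)c2ccc(OC)c(OC)c2)[C@H]1[C@H](O[Si](CC)(CC)CC)C(C)C
A1 | alternative 1 | exo [5+2] cycloadduct: sulfinyl cyclopentanone fused to an 8-oxabicyclo[3.2.1]octenone (oxygen bridge C6–O–C10, C9 ketone, C7=C8) | O=C1CC[C@@]2(C)[C@]1([S@@](=O)c1ccc(C)cc1)[C@@H]3C=C(C)C(=O)[C@H]2O3
A2 | alternative 1 | 3-methyl-2-(p-tolylsulfinyl)cyclopent-2-en-1-one, single enantiomer at sulfur as in A1 | CC1=C([S@@](=O)c2ccc(C)cc2)C(=O)CC1
A3 | alternative 1 | 6-acetoxy-4-methyl-2H-pyran-3(6H)-one (racemic) | CC(=O)OC1C=C(C)C(=O)CO1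
A4 | alternative 2 | bicyclic 1,4-diene ester with C4 ketal | COC(=O)C1=CC[C@@]2(C)CCC3(OCCO3)C2=CC1
A5 | alternative 2 | methyl 2-diazobut-3-enoate | C=CC(=[N+]=[N-])C(=O)OC
A6 | alternative 2 | 6-ethenyl-7-methyl-1,4-dioxaspiro[4.4]non-6-ene | C=CC1=C(C)CCC12OCCO2
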